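**Plan**
1. Retrosynthesis: cut C-6–C-8' together with C-7'–O (one oxidative radical event), then C-6–C-1' (reductive alkylation), then the two C-4 prenyl bonds (alkylative dearomatisation of 2,4,6-trihydroxyacetophenone), then C-2'–C-3' (aldol) back to the 1,2-seco keto aldehyde of (R)-limonene.
2. Forward: the cyclopentane is made first (all ten carbons of the C-1'…C-8' unit come from limonene), the cyclohexanetrione second, the two are joined through C-1', and the spiro carbocycle C-6/C-1'/C-2'/C-6'/C-7'/C-8' is closed last.
3. Enabling feature: C-6 of the trione ring lies between the C-1 and C-5 carbonyls and is an enolisable 1,3-dicarbonyl carbon, oxidisable to a tertiary radical. Across the trans-1,2-disubstituted cyclopentane (C-2'/C-6') the isopropenyl CH2 (C-8') is the terminus of a 5-substituted hex-5-enyl chain, so 6-endo attack closes the ring and the tertiary C-7' radical takes up O2.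
4. Stereochemistry: C-6' from (R)-limonene; C-3' by epoxidation anti to the isopropenyl group; C-2' under thermodynamic control (epimerisable formyl carbon, trans to both neighbours); C-6 (spiro) and C-7' in the key step (chair transition state, equatorial O2 capture).
5. Helper: a triethylsilyl ether on O-3' (blocks elimination, retro-aldol and ketalisation with the trione), removed in the last step; the hydroperoxide is reduced in the key-step flask.

Key step: step 8

Remarks. Locants used for 13–17: trione ring C-1 (C=O next to the acetyl-bearing C-2), C-3 (enol carbon), C-4 (gem-diprenyl), C-5 (C=O), C-6 (spiro carbon); terpene unit C-1' (CH2 on C-6), C-2', C-3' (C(CH3)O), C-4', C-5', C-6', C-7' (C(CH3)O), C-8' (CH2). Assumption: the enolised β-triketones are drawn as one tautomer (that of the target SMILES); the tautomers interconvert freely.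

**Route**

Step 1
Reactants: 1 (R)-(+)-limonene
Product: 3 (3R)-6-oxo-3-(prop-1-en-2-yl)heptanal, via secondary ozonide 2 (not isolated)
Conditions: O3 (1.0 equiv), CH2Cl2, −78 °C; then PPh3, −78 °C to rt
Reagents that add atoms: ozone, O=[O+][O-]
Why: Criegee ozonolysis with reductive work-up should cleave the trisubstituted ring alkene, which is more electron-rich than the 1,1-disubstituted isopropenyl group, with one equivalent of ozone and without touching the stereocentre.

Step 2
Reactants: 3 (3R)-6-oxo-3-(prop-1-en-2-yl)heptanal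
Product: 5 (5S)-2-methyl-5-(prop-1-en-2-yl)cyclopent-1-ene-1-carbaldehyde, via aldol adduct 4 (not isolated)
Conditions: piperidine (cat.), AcOH (cat.), benzene, reflux, Dean–Stark
Reagents that add atoms: none
Why: Intramolecular aldol condensation under enamine catalysis (5-enolexo) should join the aldehyde α-carbon to the methyl ketone and dehydrate to the conjugated tetrasubstituted enal, the stereocentre being non-enolisable.

Step 3
Reactants: 5 (5S)-2-methyl-5-(prop-1-en-2-yl)cyclopent-1-ene-1-carbaldehyde
Product: 6 (1S,2S,5R)-5-methyl-2-(prop-1-en-2-yl)-6-oxabicyclo[3.1.0]hexane-1-carbaldehyde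
Conditions: 30% H2O2, NaOH (cat.), MeOH, 0 °C
Reagents that add atoms: hydrogen peroxide, OO
Why: Weitz–Scheffer nucleophilic epoxidation should attack only the electron-poor enal double bond (the isopropenyl group is inert to hydroperoxide anion) and close the oxirane on the face anti to the adjacent isopropenyl group, which sets the C–O bond of the later C-3' carbinol.

Step 4
Reactants: 6 (1S,2S,5R)-5-methyl-2-(prop-1-en-2-yl)-6-oxabicyclo[3.1.0]hexane-1-carbaldehyde
Product: 7 (1S,2R,5R)-2-hydroxy-2-methyl-5-(prop-1-en-2-yl)cyclopentane-1-carbaldehyde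
Conditions: SmI2 (2.2 equiv), THF/MeOH, −90 °C; pH 7 buffer
Reagents that add atoms: none
Why: Single-electron reduction of the α,β-epoxy carbonyl (ketyl, Cα–O fragmentation, second electron, protonation by MeOH) should cleave only the α C–O bond, so the tertiary carbinol keeps its oxygen with retention, while the re-formed formyl-bearing centre is epimerisable and should settle trans to both the isopropenyl and the methyl group (any cis epimer converges in step 7).

Step 5
Reactants: 7 (1S,2R,5R)-2-hydroxy-2-methyl-5-(prop-1-en-2-yl)cyclopentane-1-carbaldehyde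
Product: 8 (1S,2R,5R)-2-methyl-5-(prop-1-en-2-yl)-2-[(triethylsilyl)oxy]cyclopentane-1-carbaldehyde
Conditions: TESOTf, 2,6-lutidine, CH2Cl2, −78 °C
Reagents that add atoms: triethylsilyl triflate, CC[Si](CC)(CC)OS(=O)(=O)C(F)(F)F
Why: Silylation of the tertiary alcohol with a silyl triflate and a hindered base at low temperature is the standard protection of aldol-type β-hydroxy aldehydes and should stop retro-aldol cleavage, dehydration and later hemiketalisation with the trione.

Step 6
Reactants: 9 1-(2,4,6-trihydroxyphenyl)ethan-1-one; 10 1-bromo-3-methylbut-2-ene (2.1 equiv)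
Product: 12 2-acetyl-3,5-dihydroxy-4,4-bis(3-methylbut-2-en-1-yl)cyclohexa-2,5-dien-1-one, via monoprenyl acetophenone 11 (not isolated)
Conditions: NaOMe (2.2 equiv), MeOH, 0 °C to rt; chromatographic removal of the 3,5-di- and triprenyl isomers
Reagents that add atoms: none
Why: Alkylative dearomatisation of the acylphloroglucinol anion should place two prenyl groups on the same ring carbon, the second C-alkylation breaking aromaticity and leaving the remaining ring CH (later C-6) as the only free nucleophilic carbon.

Step 7
Reactants: 8 (1S,2R,5R)-2-methyl-5-(prop-1-en-2-yl)-2-[(triethylsilyl)oxy]cyclopentane-1-carbaldehyde; 12 2-acetyl-3,5-dihydroxy-4,4-bis(3-methylbut-2-en-1-yl)cyclohexa-2,5-dien-1-one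
Product: 14 2-acetyl-3,5-dihydroxy-4,4-bis(3-methylbut-2-en-1-yl)-6-({(1S,2R,5R)-2-methyl-5-(prop-1-en-2-yl)-2-[(triethylsilyl)oxy]cyclopentyl}methyl)cyclohexa-2,5-dien-1-one, via Knoevenagel alkylidene 13 (not isolated)
Conditions: L-proline (20 mol%), Hantzsch ester (1.1 equiv), CH2Cl2, rt
Reagents that add atoms: none
Why: Organocatalytic reductive alkylation (Knoevenagel condensation then transfer hydrogenation) should condense the aldehyde with the free ring carbon of 12 and reduce the alkylidene trione 13 by conjugate hydride delivery to C-1', the formyl α-carbon equilibrating through the enamine so that C-2' enters 14 in the all-trans arrangement.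

Step 8
Reactants: 14 (cyclisation precursor, full name in the list)
Product: 16 (6S,2'S,3'R,6'R,7'R)-spiro carbinol carrying 3'-OSiEt3 (full description in the list), via tertiary hydroperoxide 15 (not isolated)
Conditions: Mn(OAc)3·2H2O (0.2 equiv), O2 (1 atm), AcOH, 23 °C; then PPh3, rt
Reagents that add atoms: dioxygen, O=O
Why: Mn(III) should oxidise the C-6 enol to a doubly acyl-stabilised tertiary radical that adds to the CH2 terminus C-8' of the isopropenyl group; the tertiary C-7' radical is captured by O2, the peroxyl is reduced by Mn(II) to hydroperoxide 15 (regenerating Mn(III)), and PPh3 reduces the O–O bond to the carbinol. The closest known reaction type is the Mn(III)-based oxidative free-radical cyclisation of unsaturated 1,3-dicarbonyl compounds, as applied to dearomatised acylphloroglucinols, with aerobic hydroperoxide termination. The cyclohexane closes 6-endo-trig, since attack at the unsubstituted terminus gives a tertiary radical whereas 5-exo attack would join two quaternary carbons and leave a primary radical. The spiro centre C-6 is set in a chair transition state fixed by the trans ring fusion, in which the flat acyl-enol arm (C-1) should take the axial site under the forming ring and the arm bearing the out-of-plane geminal prenyls (C-5) the equatorial site; C-7' is set by O2 approaching the planar radical from the equatorial side, because the oxygen of the axial C-1 carbonyl covers the axial lobe, which leaves the methyl group axial and the oxygen equatorial. The step needs the spiro closure to outrun both a bridged 5-exo addition to a C-4 prenyl group and oxygenation at C-6: the spiro closure is strain-free and pre-organised by the trans-disposed ring substituents, the bridged closure would build a strained bicyclo[3.2.1]octanetrione, and O2 addition to the stabilised C-6 radical should be reversible whereas that to the tertiary alkyl radical is not.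

Step 9
Reactants: 16 (6S,2'S,3'R,6'R,7'R)-spiro carbinol carrying 3'-OSiEt3
Product: 17 CNP0266834.1 (target)
Conditions: HF·pyridine, THF, 0 °C to rt
Reagents that add atoms: none
Why: Fluoride-mediated cleavage of the tertiary triethylsilyl ether under buffered, mildly acidic conditions should free the C-3' alcohol without dehydrating either tertiary carbinol or disturbing the acidic triketone.

**Compound list**
1 | (R)-(+)-limonene, (4R)-1-methyl-4-(prop-1-en-2-yl)cyclohex-1-ene | CC1=CC[C@@H](CC1)C(C)=C | starting material
2 | secondary ozonide, (4R)-1-methyl-4-(prop-1-en-2-yl)-7,8,9-trioxabicyclo[4.2.1]nonane (acetal carbons not defined) | CC12OC(C[C@@H](CC1)C(C)=C)OO2 | intermediate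
3 | (3R)-6-oxo-3-(prop-1-en-2-yl)heptanal | O=CC[C@@H](CCC(C)=O)C(C)=C | intermediate
4 | aldol adduct, (5R)-2-hydroxy-2-methyl-5-(prop-1-en-2-yl)cyclopentane-1-carbaldehyde (C-1/C-2 epimers) | O=CC1[C@@H](CCC1(C)O)C(C)=C | intermediate
5 | (5S)-2-methyl-5-(prop-1-en-2-yl)cyclopent-1-ene-1-carbaldehyde | O=CC1=C(C)CC[C@H]1C(C)=C | intermediate
6 | (1S,2S,5R)-5-methyl-2-(prop-1-en-2-yl)-6-oxabicyclo[3.1.0]hexane-1-carbaldehyde (oxirane trans to isopropenyl) | O=C[C@@]12O[C@]1(C)CC[C@H]2C(C)=C | intermediate
7 | (1S,2R,5R)-2-hydroxy-2-methyl-5-(prop-1-en-2-yl)cyclopentane-1-carbaldehyde | O=C[C@H]1[C@@H](CC[C@@]1(C)O)C(C)=C | intermediate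
8 | (1S,2R,5R)-2-methyl-5-(prop-1-en-2-yl)-2-[(triethylsilyl)oxy]cyclopentane-1-carbaldehyde | O=C[C@H]1[C@@H](CC[C@@]1(C)O[Si](CC)(CC)CC)C(C)=C | intermediate
9 | 1-(2,4,6-trihydroxyphenyl)ethan-1-one | CC(=O)c1c(O)cc(O)cc1O | starting material
10 | 1-bromo-3-methylbut-2-ene (prenyl bromide) | CC(C)=CCBr | starting material
11 | 1-[2,4,6-trihydroxy-3-(3-methylbut-2-en-1-yl)phenyl]ethan-1-one | CC(=O)c1c(O)cc(O)c(CC=C(C)C)c1O | intermediate
12 | 2-acetyl-3,5-dihydroxy-4,4-bis(3-methylbut-2-en-1-yl)cyclohexa-2,5-dien-1-one | CC(=O)C1=C(O)C(CC=C(C)C)(CC=C(C)C)C(O)=CC1=O | intermediate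
13 | Knoevenagel alkylidene, 2-acetyl-3-hydroxy-4,4-bis(3-methylbut-2-en-1-yl)-6-({(1S,2R,5R)-2-methyl-5-(prop-1-en-2-yl)-2-[(triethylsilyl)oxy]cyclopentyl}methylidene)cyclohex-2-ene-1,5-dione (exocyclic C=C geometry not defined) | CC(=O)C1=C(O)C(CC=C(C)C)(CC=C(C)C)C(=O)C(=C[C@H]2[C@@H](CC[C@@]2(C)O[Si](CC)(CC)CC)C(C)=C)C1=O | intermediate
14 | 2-acetyl-3,5-dihydroxy-4,4-bis(3-methylbut-2-en-1-yl)-6-({(1S,2R,5R)-2-methyl-5-(prop-1-en-2-yl)-2-[(triethylsilyl)oxy]cyclopentyl}methyl)cyclohexa-2,5-dien-1-one | CC(=O)C1=C(O)C(CC=C(C)C)(CC=C(C)C)C(O)=C(C[C@H]2[C@@H](CC[C@@]2(C)O[Si](CC)(CC)CC)C(C)=C)C1=O | intermediate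
15 | tertiary hydroperoxide, as 16 but with equatorial OOH at C-7'; (6S,2'S,3'R,6'R,7'R) | CC(=O)C1=C(O)C(CC=C(C)C)(CC=C(C)C)C(=O)[C@@]2(C[C@H]3[C@@H](CC[C@@]3(C)O[Si](CC)(CC)CC)[C@](C)(OO)C2)C1=O | intermediate
16 | 2-acetyl-3-hydroxy-4,4-bis(3-methylbut-2-en-1-yl)cyclohex-2-ene-1,5-dione spiro-fused at C-6 to the six-membered ring of a trans-fused octahydroindene (ring C-6/C-1'/C-2'/C-6'/C-7'/C-8'), with 3'-methyl-3'-OSiEt3 and 7'-methyl-7'-OH (OH equatorial, methyl axial, C-1 carbonyl axial); (6S,2'S,3'R,6'R,7'R) | CC(=O)C1=C(O)C(CC=C(C)C)(CC=C(C)C)C(=O)[C@@]2(C[C@H]3[C@@H](CC[C@@]3(C)O[Si](CC)(CC)CC)[C@](C)(O)C2)C1=O | intermediate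
17 | CNP0266834.1, as 16 with free 3'-OH; (6S,2'S,3'R,6'R,7'R) | CC(=O)C1=C(O)C(CC=C(C)C)(CC=C(C)C)C(=O)[C@@]2(C[C@H]3[C@@H](CC[C@@]3(C)O)[C@](C)(O)C2)C1=O | target

**Step count and risks**
Total steps: 9. Longest linear sequence: 8 (steps 1–5, 7, 8, 9).

Step 8. What may go wrong: the C-6 radical is diverted before it reaches C-8', either by bridged 5-exo addition to one of the geminal prenyl groups or by capture of O2 at C-6 itself; the facial selectivity at C-6 may also be lower than argued. Fallback: close the ring by a two-electron path that the prenyl groups cannot join. It sets out from aldehyde 8. Epoxidation of the isopropenyl group with dimethyldioxirane (acetone, 0 °C) would give (1S,2R,5R)-2-methyl-5-[(2S)-2-methyloxiran-2-yl]-2-[(triethylsilyl)oxy]cyclopentane-1-carbaldehyde F1 together with its oxirane epimer. Reductive alkylation with 12 under the conditions of step 7 would give the epoxy trione F2. A mild base (K2CO3, DMF, 50 °C) should then let the C-6 enolate open the oxirane at its CH2 terminus (6-endo-tet at the primary carbon). Only the (S)-oxirane can place its C–O bond anti-periplanar and equatorial in the chair, so the unwanted epimer is left behind, and the product is 16, where the route is rejoined before step 9.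

Step 4. What may go wrong: reductive dimerisation of the aldehyde ketyl (pinacol coupling) competes with C–O fragmentation, and the free tertiary aldol 7 undergoes retro-aldol cleavage or dehydration on work-up. Fallback: carry out the C–O cleavage at the ester oxidation level, where it is well established. It sets out from 6. Pinnick oxidation (NaClO2, NaH2PO4, 2-methyl-2-butene) would give the epoxy acid F3 and TMSCHN2/MeOH the methyl ester F4. SmI2 with HMPA and a proton source would give methyl (1S,2R,5R)-2-hydroxy-2-methyl-5-(prop-1-en-2-yl)cyclopentane-1-carboxylate F5, and TESOTf/2,6-lutidine its silyl ether F6. DIBAL-H at −78 °C would then give aldehyde 8, where the route is rejoined (the α-centre is again equilibrated in step 7).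

Step 7. What may go wrong: condensation of the α-branched formyl group next to the quaternary silyloxy carbon with the hindered diprenyl trione is slow, so that β-elimination of triethylsilanol through the enamine overtakes C–C bond formation. Fallback: change the order of events so that the aldehyde meets an unhindered aromatic nucleophile. It sets out from 8 and 9. The same amine/Hantzsch-ester reductive alkylation with 9 in excess would give 1-[2,4,6-trihydroxy-3-({(1S,2R,5R)-2-methyl-5-(prop-1-en-2-yl)-2-[(triethylsilyl)oxy]cyclopentyl}methyl)phenyl]ethan-1-one F7. Geminal diprenylation with 10 (NaOMe, MeOH, 0 °C) should then dearomatise the ring at the less hindered, prenyl-bearing carbon and give 14, where the route is rejoined before step 8.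

**Further compounds**
F1 | step 8 | (1S,2R,5R)-2-methyl-5-[(2S)-2-methyloxiran-2-yl]-2-[(triethylsilyl)oxy]cyclopentane-1-carbaldehyde | O=C[C@H]1[C@@H](CC[C@@]1(C)O[Si](CC)(CC)CC)[C@@]2(C)CO2
F2 | step 8 | 2-acetyl-3,5-dihydroxy-4,4-bis(3-methylbut-2-en-1-yl)-6-({(1S,2R,5R)-2-methyl-5-[(2S)-2-methyloxiran-2-yl]-2-[(triethylsilyl)oxy]cyclopentyl}methyl)cyclohexa-2,5-dien-1-one | CC(=O)C1=C(O)C(CC=C(C)C)(CC=C(C)C)C(O)=C(C[C@H]2[C@@H](CC[C@@]2(C)O[Si](CC)(CC)CC)[C@@]3(C)CO3)C1=O
F3 | step 4 | (1S,2S,5R)-5-methyl-2-(prop-1-en-2-yl)-6-oxabicyclo[3.1.0]hexane-1-carboxylic acid | OC(=O)[C@@]12O[C@]1(C)CC[C@H]2C(C)=C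
F4 | step 4 | methyl (1S,2S,5R)-5-methyl-2-(prop-1-en-2-yl)-6-oxabicyclo[3.1.0]hexane-1-carboxylate | COC(=O)[C@@]12O[C@]1(C)CC[C@H]2C(C)=C
F5 | step 4 | methyl (1S,2R,5R)-2-hydroxy-2-methyl-5-(prop-1-en-2-yl)cyclopentane-1-carboxylate | COC(=O)[C@H]1[C@@H](CC[C@@]1(C)O)C(C)=C
F6 | step 4 | methyl (1S,2R,5R)-2-methyl-5-(prop-1-en-2-yl)-2-[(triethylsilyl)oxy]cyclopentane-1-carboxylate | COC(=O)[C@H]1[C@@H](CC[C@@]1(C)O[Si](CC)(CC)CC)C(C)=C
F7 | step 7 | 1-[2,4,6-trihydroxy-3-({(1S,2R,5R)-2-methyl-5-(prop-1-en-2-yl)-2-[(triethylsilyl)oxy]cyclopentyl}methyl)phenyl]ethan-1-one | CC(=O)c1c(O)cc(O)c(C[C@H]2[C@@H](CC[C@@]2(C)O[Si](CC)(CC)CC)C(C)=C)c1O
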